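## Retrosynthetic overview (disconnections, listed from the building blocks up)

1. Z-allylic alcohol arm: prop-2-yn-1-ol 1 gives, through magnesacycle 2, the (Z)-alkenyl iodide 3; the arm is cut at its sp3–sp2 bond (Suzuki).
2. Backbone C1–C7: cycloheptene 4 is opened (through hydroperoxide 5) to the mono-masked dialdehyde 6, whose two alpha-carbons become the two stereocentres.
3. C2 centre: new metal-free photo-organocatalytic alpha-(2-borylethyl)ation of 6 with vinylboronate 7 (aldehyde 8, alcohol 9), acetate 10 put on at once, Suzuki coupling with 3 to 11, unmasking to aldehyde 12.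
4. C6 centre: organo-SOMO alpha-allylation of 12 with allylsilane 13 under the mirror-image catalyst (aldehyde 14, diol 15).
5. Rings: none is formed; the butenolide is bought as bromide 16 and joined last by B-alkyl Suzuki coupling through borane 17 to give target 18.

Assumption: the SMILES is read as (2R,6S)-6-(hydroxymethyl)-2-[(3Z)-5-hydroxy-4-methylpent-3-en-1-yl]-9-(2-oxo-2,5-dihydrofuran-3-yl)nonyl acetate; 7, 13, 16, both enantiomers of the imidazolidinone catalyst and 4CzIPN are taken as purchasable; the catalyst enantiomers are assigned from the usual steric model (E-enamine turned away from tert-butyl, benzyl arm shielding one face) and were not checked against a measured rotation.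

## Route

Step 1
Reactants: 1 prop-2-yn-1-ol
Product: 3 (Z)-3-iodo-2-methylprop-2-en-1-ol, via 4-methyl-2,5-dihydro-1,2-oxamagnesole 2 (not isolated)
Conditions: MeMgBr (2.5 equiv), CuI (10 mol %), THF, −10 °C → rt; then I2 (1.2 equiv), −10 °C → rt
Reagents that add atoms: methylmagnesium bromide C[Mg]Br; iodine II
Why: CuI-catalysed anti-carbomagnesiation of the propargylic alkoxide (Duboudin type) puts methyl on C2 and magnesium on C3 inside a five-membered O–Mg chelate, so iodinolysis with retention gives only the Z iodide (I cis to CH2OH).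

Step 2
Reactants: 4 cycloheptene
Product: 6 7,7-dimethoxyheptanal, via methoxy hydroperoxide 5 (not isolated)
Conditions: O3, CH2Cl2/MeOH, −78 °C; TsOH (10 mol %), rt; NaHCO3; Me2S, rt
Reagents that add atoms: ozone [O-][O+]=O; methanol CO
Why: unsymmetrical (Schreiber-type) ozonolysis, in which MeOH traps the carbonyl oxide end as a methoxy hydroperoxide while TsOH acetalises the aldehyde end, and Me2S then reduces only the hydroperoxide end to the free aldehyde.

Step 3
Reactants: 6 7,7-dimethoxyheptanal; 7 2-ethenyl-4,4,5,5-tetramethyl-1,3,2-dioxaborolane (3 equiv)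
Product: 9 (S)-7,7-dimethoxy-2-[2-(4,4,5,5-tetramethyl-1,3,2-dioxaborolan-2-yl)ethyl]heptan-1-ol, via boryl aldehyde 8 (not isolated)
Conditions: (2S,5S)-5-benzyl-2-tert-butyl-3-methylimidazolidin-4-one·CF3CO2H (20 mol %), 4CzIPN (2 mol %), 2,4,6-triisopropylbenzenethiol (10 mol %), H2O (3 equiv), DME, 450 nm LEDs, −10 °C; then NaBH4, EtOH, −10 → 0 °C
Reagents that add atoms: none
Why: Proposed new method: photoexcited 4CzIPN oxidises the chiral E-enamine of 6 to an electrophilic three-pi-electron enaminyl radical cation whose Si face is open (benzyl arm covers the Re face, olefin turned away from tert-butyl), this adds to the CH2 terminus of 7 to give a boron-stabilised alpha-boryl radical that takes H from the thiol, the thiyl radical is reduced back by the 4CzIPN radical anion and iminium hydrolysis releases (S)-8, which NaBH4 reduces before it can racemise; the closest known reaction type is the photoredox/enamine/hydrogen-atom-transfer alpha-alkylation of aldehydes with olefins, together with radical additions to vinylboronic esters, here untested with a vinylboronate partner and an organic photocatalyst.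

Step 4
Reactants: 9 (S)-7,7-dimethoxy-2-[2-(4,4,5,5-tetramethyl-1,3,2-dioxaborolan-2-yl)ethyl]heptan-1-ol
Product: 10 (S)-7,7-dimethoxy-2-[2-(4,4,5,5-tetramethyl-1,3,2-dioxaborolan-2-yl)ethyl]heptyl acetate
Conditions: Ac2O, pyridine, DMAP (5 mol %), CH2Cl2, 0 °C → rt
Reagents that add atoms: acetic anhydride CC(=O)OC(C)=O
Why: DMAP-catalysed O-acylation of the only hydroxyl puts on the acetate of the target, which then serves as its own protecting group; boronate and acetal are inert.

Step 5
Reactants: 10 (S)-7,7-dimethoxy-2-[2-(4,4,5,5-tetramethyl-1,3,2-dioxaborolan-2-yl)ethyl]heptyl acetate; 3 (Z)-3-iodo-2-methylprop-2-en-1-ol (1.3 equiv)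
Product: 11 (R)-2-[(3Z)-5-hydroxy-4-methylpent-3-en-1-yl]-7,7-dimethoxyheptyl acetate
Conditions: Pd(OAc)2 (5 mol %), SPhos (10 mol %), K3PO4 (3 equiv), toluene/H2O (10:1), 70 °C
Reagents that add atoms: none
Why: Suzuki–Miyaura sp3–sp2 coupling of a primary alkyl pinacol boronate with an alkenyl iodide keeps the Z geometry of 3, the bulky electron-rich SPhos favours transmetalation over beta-hydride loss, and biphasic K3PO4 spares acetate and acetal; C2 is untouched (its label changes from S to R only because the new arm outranks the linker).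

Step 6
Reactants: 11 (R)-2-[(3Z)-5-hydroxy-4-methylpent-3-en-1-yl]-7,7-dimethoxyheptyl acetate
Product: 12 (R)-2-[(3Z)-5-hydroxy-4-methylpent-3-en-1-yl]-7-oxoheptyl acetate
Conditions: TsOH·H2O (10 mol %), THF/H2O (4:1), rt
Reagents that add atoms: water O
Why: acid-catalysed hydrolysis of the dimethyl acetal; the primary acetate, the allylic alcohol and the remote stereocentre are stable to catalytic TsOH in wet THF.

Step 7
Reactants: 12 (R)-2-[(3Z)-5-hydroxy-4-methylpent-3-en-1-yl]-7-oxoheptyl acetate; 13 allyltrimethylsilane (2.5 equiv)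
Product: 15 (2R,6S)-6-(hydroxymethyl)-2-[(3Z)-5-hydroxy-4-methylpent-3-en-1-yl]non-8-en-1-yl acetate, via allyl aldehyde 14 (not isolated)
Conditions: (2R,5R)-5-benzyl-2-tert-butyl-3-methylimidazolidin-4-one·CF3CO2H (20 mol %), (NH4)2Ce(NO3)6 (2 equiv), NaHCO3 (2 equiv), H2O (2 equiv), DME, −20 °C; then NaBH4, EtOH, −20 → 0 °C
Reagents that add atoms: none
Why: organo-SOMO alpha-allylation (MacMillan type), in which (NH4)2Ce(NO3)6 oxidises the enamine to its radical cation, allylsilane 13 traps it on the Re face left open by the (2R,5R) catalyst, and a second oxidation with loss of the silyl cation gives (S)-aldehyde 14, reduced at once by NaBH4; C6 is under pure catalyst control because C2 is five bonds away, and the mirror-image catalyst to step 3 is needed because the two centres have opposite local handedness.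

Step 8
Reactants: 15 (2R,6S)-6-(hydroxymethyl)-2-[(3Z)-5-hydroxy-4-methylpent-3-en-1-yl]non-8-en-1-yl acetate; 16 3-bromofuran-2(5H)-one (1.5 equiv)
Product: 18 (2R,6S)-6-(hydroxymethyl)-2-[(3Z)-5-hydroxy-4-methylpent-3-en-1-yl]-9-(2-oxo-2,5-dihydrofuran-3-yl)nonyl acetate, via alkylborane 17 (not isolated)
Conditions: 9-BBN (3.5 equiv), THF, 0 °C → rt; then 16, Pd(dppf)Cl2 (10 mol %), AsPh3 (10 mol %), Cs2CO3 (3 equiv), DMF/H2O, rt
Reagents that add atoms: none
Why: 9-BBN hydroborates only the terminal olefin anti-Markovnikov (the trisubstituted olefin is far slower; the hydroxyls are O-borylated and freed again by aqueous base), and B-alkyl Suzuki–Miyaura coupling with the alpha-bromo butenolide at rt spares acetate and lactone; no stereocentre is touched.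

## Compound list

1 | prop-2-yn-1-ol | C#CCO | starting material
2 | 4-methyl-2,5-dihydro-1,2-oxamagnesole (cyclic (Z)-alkenylmagnesium alkoxide) | CC1=C[Mg]OC1 | intermediate
3 | (Z)-3-iodo-2-methylprop-2-en-1-ol | C/C(CO)=C/I | intermediate
4 | cycloheptene | C1=CCCCCC1 | starting material
5 | 1-hydroperoxy-1,7,7-trimethoxyheptane | COC(OO)CCCCCC(OC)OC | intermediate
6 | 7,7-dimethoxyheptanal | O=CCCCCCC(OC)OC | intermediate
7 | 2-ethenyl-4,4,5,5-tetramethyl-1,3,2-dioxaborolane (vinylboronic acid pinacol ester) | C=CB1OC(C)(C)C(C)(C)O1 | starting material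
8 | (S)-7,7-dimethoxy-2-[2-(4,4,5,5-tetramethyl-1,3,2-dioxaborolan-2-yl)ethyl]heptanal | O=C[C@@H](CCB1OC(C)(C)C(C)(C)O1)CCCCC(OC)OC | intermediate
9 | (S)-7,7-dimethoxy-2-[2-(4,4,5,5-tetramethyl-1,3,2-dioxaborolan-2-yl)ethyl]heptan-1-ol | OC[C@@H](CCB1OC(C)(C)C(C)(C)O1)CCCCC(OC)OC | intermediate
10 | (S)-7,7-dimethoxy-2-[2-(4,4,5,5-tetramethyl-1,3,2-dioxaborolan-2-yl)ethyl]heptyl acetate | CC(=O)OC[C@@H](CCB1OC(C)(C)C(C)(C)O1)CCCCC(OC)OC | intermediate
11 | (R)-2-[(3Z)-5-hydroxy-4-methylpent-3-en-1-yl]-7,7-dimethoxyheptyl acetate | CC(=O)OC[C@@H](CC/C=C(/C)CO)CCCCC(OC)OC | intermediate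
12 | (R)-2-[(3Z)-5-hydroxy-4-methylpent-3-en-1-yl]-7-oxoheptyl acetate | CC(=O)OC[C@@H](CC/C=C(/C)CO)CCCCC=O | intermediate
13 | allyltrimethylsilane | C=CC[Si](C)(C)C | starting material
14 | (2R,6S)-6-formyl-2-[(3Z)-5-hydroxy-4-methylpent-3-en-1-yl]non-8-en-1-yl acetate | CC(=O)OC[C@@H](CC/C=C(/C)CO)CCC[C@H](C=O)CC=C | intermediate
15 | (2R,6S)-6-(hydroxymethyl)-2-[(3Z)-5-hydroxy-4-methylpent-3-en-1-yl]non-8-en-1-yl acetate | CC(=O)OC[C@@H](CC/C=C(/C)CO)CCC[C@H](CO)CC=C | intermediate
16 | 3-bromofuran-2(5H)-one | O=C1OCC=C1Br | starting material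
17 | (2R,6R)-9-(9-borabicyclo[3.3.1]nonan-9-yl)-6-(hydroxymethyl)-2-[(3Z)-5-hydroxy-4-methylpent-3-en-1-yl]nonyl acetate (C6 unchanged in space; labelled R only because the boron arm ranks below the linker) | CC(=O)OC[C@@H](CC/C=C(/C)CO)CCC[C@H](CO)CCCB1C2CCCC1CCC2 | intermediate
18 | (2R,6S)-6-(hydroxymethyl)-2-[(3Z)-5-hydroxy-4-methylpent-3-en-1-yl]-9-(2-oxo-2,5-dihydrofuran-3-yl)nonyl acetate | CC(=O)OC[C@@H](CC/C=C(/C)CO)CCC[C@H](CO)CCCC1=CCOC1=O | target

## Step count

Total steps: 8. Longest linear sequence: 7 (steps 2–8, cycloheptene to target); step 1 is a one-step side branch.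

## Steps most likely to fail, and fallbacks

**Step 3 (the proposed new step).** The thiol co-catalyst may be consumed by thiol-ene addition to 7, the enaminyl radical cation may add too slowly to the mildly electron-poor vinylboronate, or the ee may be low. The fallback uses known chemistry, sets out from 6 and comes back at 11, at the cost of two extra steps. Aldehyde 6 is alpha-hydroxymethylated with aqueous formaldehyde under (R)-alpha,alpha-diphenylprolinol trimethylsilyl ether catalysis (toluene, pH 7 buffer) to (S)-2-(hydroxymethyl)-7,7-dimethoxyheptanal F1. This is methylenated at once under neutral conditions (PPh3, Me3SiCHN2, 2-propanol, RhCl(PPh3)3 cat., THF) to (R)-2-ethenyl-7,7-dimethoxyheptan-1-ol F2. Acetylation (Ac2O, pyridine) gives (R)-2-ethenyl-7,7-dimethoxyheptyl acetate F3. 9-BBN adds to the vinyl group to give (S)-2-[2-(9-borabicyclo[3.3.1]nonan-9-yl)ethyl]-7,7-dimethoxyheptyl acetate F4, which is coupled in the same flask with 3 (Pd(dppf)Cl2, AsPh3, Cs2CO3, DMF/H2O, rt) to give 11.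

**Step 7.** (NH4)2Ce(NO3)6 may damage the free allylic alcohol or the trisubstituted olefin of 12. Two catalyst-controlled steps at about 95:5 er each would also leave about 10 % of 1,5-diastereomers that are hard to remove, so both steps must be run cold. The fallback moves the oxidative allylation ahead of the alkenyl coupling, so the oxidant only meets a boronate and an acetate; it sets out from 10 and comes back at 15. Acetal hydrolysis of 10 (TsOH, THF/H2O) gives (S)-7-oxo-2-[2-(4,4,5,5-tetramethyl-1,3,2-dioxaborolan-2-yl)ethyl]heptyl acetate F5. The same allylation with 13, (NH4)2Ce(NO3)6 and the (2R,5R) catalyst gives (2S,6S)-6-formyl-2-[2-(4,4,5,5-tetramethyl-1,3,2-dioxaborolan-2-yl)ethyl]non-8-en-1-yl acetate F6, reduced in the flask by NaBH4 to (2S,6S)-6-(hydroxymethyl)-2-[2-(4,4,5,5-tetramethyl-1,3,2-dioxaborolan-2-yl)ethyl]non-8-en-1-yl acetate F7. Suzuki coupling of F7 with 3 under the step 5 conditions then gives 15.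

**Step 8.** The alpha-bromo butenolide and the product lactone are base-sensitive, and the coupling runs on a substrate with two free hydroxyls. The fallback builds the butenolide on the olefin instead of coupling it; it sets out from 15 and ends at 18. A [CpRu(MeCN)3]PF6-catalysed Alder-ene coupling (Trost type) of the terminal olefin of 15 with ethyl 4-hydroxybut-2-ynoate in acetone gives ethyl (2Z)-4-hydroxy-2-[(2E,4S,8R)-9-acetoxy-4-(hydroxymethyl)-8-[(3Z)-5-hydroxy-4-methylpent-3-en-1-yl]non-2-en-1-yl]but-2-enoate F8. This lactonises in the flask to (2R,6S,7E)-6-(hydroxymethyl)-2-[(3Z)-5-hydroxy-4-methylpent-3-en-1-yl]-9-(2-oxo-2,5-dihydrofuran-3-yl)non-7-en-1-yl acetate F9. RhCl(PPh3)3 under H2 (1 atm, benzene/EtOH) then saturates only the disubstituted C7=C8 olefin to give 18.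

Further compounds
F1 | step 3 | (S)-2-(hydroxymethyl)-7,7-dimethoxyheptanal | OC[C@@H](C=O)CCCCC(OC)OC
F2 | step 3 | (R)-2-ethenyl-7,7-dimethoxyheptan-1-ol | OC[C@@H](C=C)CCCCC(OC)OC
F3 | step 3 | (R)-2-ethenyl-7,7-dimethoxyheptyl acetate | CC(=O)OC[C@@H](C=C)CCCCC(OC)OC
F4 | step 3 | (S)-2-[2-(9-borabicyclo[3.3.1]nonan-9-yl)ethyl]-7,7-dimethoxyheptyl acetate | CC(=O)OC[C@@H](CCB1C2CCCC1CCC2)CCCCC(OC)OC
F5 | step 7 | (S)-7-oxo-2-[2-(4,4,5,5-tetramethyl-1,3,2-dioxaborolan-2-yl)ethyl]heptyl acetate | CC(=O)OC[C@@H](CCB1OC(C)(C)C(C)(C)O1)CCCCC=O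
F6 | step 7 | (2S,6S)-6-formyl-2-[2-(4,4,5,5-tetramethyl-1,3,2-dioxaborolan-2-yl)ethyl]non-8-en-1-yl acetate | CC(=O)OC[C@@H](CCB1OC(C)(C)C(C)(C)O1)CCC[C@H](C=O)CC=C
F7 | step 7 | (2S,6S)-6-(hydroxymethyl)-2-[2-(4,4,5,5-tetramethyl-1,3,2-dioxaborolan-2-yl)ethyl]non-8-en-1-yl acetate | CC(=O)OC[C@@H](CCB1OC(C)(C)C(C)(C)O1)CCC[C@H](CO)CC=C
F8 | step 8 | ethyl (2Z)-4-hydroxy-2-[(2E,4S,8R)-9-acetoxy-4-(hydroxymethyl)-8-[(3Z)-5-hydroxy-4-methylpent-3-en-1-yl]non-2-en-1-yl]but-2-enoate | CC(=O)OC[C@@H](CC/C=C(/C)CO)CCC[C@H](CO)/C=C/C/C(=C/CO)C(=O)OCC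
F9 | step 8 | (2R,6S,7E)-6-(hydroxymethyl)-2-[(3Z)-5-hydroxy-4-methylpent-3-en-1-yl]-9-(2-oxo-2,5-dihydrofuran-3-yl)non-7-en-1-yl acetate | CC(=O)OC[C@@H](CC/C=C(/C)CO)CCC[C@H](CO)/C=C/CC1=CCOC1=O
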